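## Structural features

The target is a depside: two benzene rings, ring A and ring B, joined by a single aryl ester that runs from the carboxyl carbon of ring A to the oxygen on C4 of ring B; there is no other ring and no stereocentre. Both rings carry the same pattern, carboxyl carbon on C1, methoxy on C2, oxygen on C4 and an unbranched pentyl chain on C6, so ring A is a 4-hydroxy-2-methoxy-6-pentylbenzoyl group and ring B the same benzoic acid acylated at O4. The fragile element is the inter-ring ester, a phenyl ester with a para-carboxyphenoxide as leaving group, which excludes hydroxide, alkoxide and strong nucleophiles late in the route; the electron-rich 4-hydroxybenzoic acid units can also lose carbon dioxide in hot acid. The real difficulty lies around C1 of each ring: the carboxyl carbon is flanked by methoxy and pentyl, which slows acyl transfer and makes esters hard to cleave, and the two ring oxygens must be told apart, methyl on the one ortho to the carboxyl and hydrogen or acyl on the para one, the reverse of what alkylation of a 2,4-dihydroxybenzoate delivers. A second demand is that two nearly identical, hindered halves be joined in one direction only, which calls for masking of one phenol and one carboxyl that can be lifted without base. The key step exploits the contiguous triad C6(pentyl)–C1(carboxyl)–C2(methoxy): C1 and C6 are adjacent and C1 sits next to the methoxy-bearing carbon, exactly the outcome when a carbon nucleophile adds to the remote carbon of a 3-methoxyaryne and an electrophile is then taken up at the near carbon. Because both rings contain this triad, one protected monomer serves for ring A and ring B.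

## Logic of the disconnections

18 is cut first at its two oxygen–benzyl bonds, the ether on the ring A phenol and the ester on the ring B carboxyl, which leads to 17. Neutral hydrogenolysis is the one unmasking that cannot touch the inter-ring ester, so both polar groups stay covered until the end. The forward step needs a substrate with nothing else reducible and a solvent that cannot transesterify.

17 is cut at the inter-ring C(=O)–O bond into acyl donor 16 (made in the flask from 13) and phenol 15. Both halves have the same skeleton, so the synthesis converges on a single monomer. The forward step must transfer an acyl group from a carbonyl with two ortho substituents to a phenol of modest nucleophilicity, and 15 must offer only that one nucleophilic site.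

15 is traced to 14 by cutting the ester oxygen–benzyl bond, and 14 to 13 by cutting the ether oxygen–benzyl bond. The hindered carboxyl is esterified more easily by alkylation at oxygen than by acyl substitution, and this sequence lets both halves come from 13. The demand is alkylation of the carboxylate without touching the free phenol.

13 is cut at two ring–substituent bonds at once, C6–pentyl and C1–carboxyl, which leads to 7, 8 and 9 through aryne 11. This removes both carbon substituents of the hindered triad in one operation and leaves an arene bearing only heteroatoms. The forward step needs a single aryne and regioselective addition, with the nucleophile at the carbon remote from methoxy.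

7 is cut at the C4 oxygen–benzyl bond (to 5 and 6), then at the sulfur–oxygen bond and the silicon–oxygen bond (to 2 and 3 through 4). The two hydroxyls of 2 have similar acidity, so they are differentiated by size: a bulky silyl group goes to the unflanked oxygen, the sulfonyl group to the flanked one, and the silyl group is then exchanged for benzyl. The demand is steric selectivity in the silylation and a desilylation that leaves the aryl sulfonate alone.

2 is cut at the C4–oxygen bond back to the formyl group of 1. The iodine, the methoxy group and the flanked hydroxyl are already in place in 1, so only an aldehyde-to-phenol oxidation is needed. The demand is that the para-hydroxyl drive aryl migration and that the hydroquinone be protected from air.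

## Other disconnections considered

Alternative 1: The cut is the C3–C4 bond of a ring that is not yet aromatic. The monomer is traced to the cyclohexenone A2 (methyl 2-methoxy-4-oxo-6-pentylcyclohex-2-ene-1-carboxylate, racemic), and that to the acyclic β-methoxy enoate diester A1 (dimethyl 2-(1-methoxyethylidene)-3-pentylpentanedioate).
- Forward key step: base would remove a γ-proton from the enol-ether methyl of A1, and the dienolate would attack the remote ester carbonyl (vinylogous Dieckmann condensation, six-membered closure with loss of methoxide) to give A2. Dehydrogenation would then give the phenol A3 (methyl 4-hydroxy-2-methoxy-6-pentylbenzoate).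
- In favour: simple acyclic esters as feedstock and enolate chemistry without cryogenic organometallics. The two oxygens are differentiated before the ring is aromatic (enol ether at C2, ketone at C4), so no selective methylation is needed.
- Against: an extra aromatisation step, with a risk of ring halogenation if it is done by halogenation–elimination, and competing deprotonation α to the saturated ester. Above all, A3 is a methyl ester flanked by two ortho groups; ring A needs the free acid, and cleaving that ester would need forcing conditions on a hydroxy acid that decarboxylates easily.
- Comparison: on structure the two plans are equal, since both give the fully differentiated monomer without regiochemical ambiguity. On mechanism Alternative 1 is the better for scale and robustness, while the chosen plan is the better in delivering the carboxylic acid itself with the C4 oxygen already benzylated. On step economy the chosen plan is ahead: four steps to 13 against roughly six (conjugate addition, enol ether formation, cyclisation, aromatisation, benzylation, ester cleavage).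

Alternative 2: The cut is the ring A C1–C6 bond, made on the intact depside. The product A5 (benzyl 4-[(2,4-dihydroxy-6-pentylbenzoyl)oxy]-2-methoxy-6-pentylbenzoate) is traced to the tetracarbonyl ester A4 (benzyl 2-methoxy-6-pentyl-4-[(3,5,7-trioxododecanoyl)oxy]benzoate), which would come from acylating phenol 15 with a triketide acyl donor.
- Forward key step: the C2 methylene of the chain in A4 would add to the C7 ketone (six-membered intramolecular aldol closure), and dehydration plus enolisation would aromatise ring A.
- In favour: the inter-ring ester would be made from an unhindered β-keto acyl donor instead of a di-ortho-substituted benzoyl donor, and on that point it is better than the chosen plan. Ring A would form under mild conditions with no protecting group of its own.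
- Against: A4 is an aryl ester of a β-keto acid and could expel the ring B phenoxide through an acylketene. Its polyketone chain also has competing closures (Claisen-type attack on the ester carbonyl, lactonisation to a pyranone) that would destroy the depside link. Ring B must still be made by another method. A5 carries both ring A oxygens free, so the methyl group would have to go onto the hydrogen-bonded ortho hydroxyl while the more reactive para hydroxyl is spared, which means protection, forced methylation and deprotection beside the labile ester.
- Comparison: on structure it solves one ring only and leaves the oxygen differentiation open, whereas the chosen plan settles both rings at once. On mechanism the aldol aromatisation is as credible as the aryne step, but its substrate is far less stable. On step economy it loses: about three steps after the key step plus the triketide donor, on top of a full synthesis of ring B.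

Alternative 3: The cut removes two ring bonds at once, C2–C3 and C4–C5 of the benzoate. A8 (methyl 2-methoxy-6-pentyl-4-[(triisopropylsilyl)oxy]benzoate) is traced to the pyranone A6 (methyl 6-methoxy-2-oxo-4-pentyl-2H-pyran-5-carboxylate) and the siloxyalkyne A7 (ethynyloxytri(propan-2-yl)silane).
- Forward key step: [4+2] cycloaddition across C3 and C6 of A6, with the nucleophilic terminal carbon of A7 bonding to the electrophilic C6, followed by cycloreversion with loss of CO2.
- In favour: convergent, and all four substituents arrive at the right oxidation level and already differentiated (methyl ether from the pyranone, silyl ether from the alkyne). No aromatisation reagent is needed and the regiochemistry follows from the polarity of both partners.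
- Against: A6 is a cyclic acyl ketene acetal, a moisture-sensitive class that would itself take several steps to make. Its donor methoxy group lowers the reactivity of the diene towards an electron-rich alkyne, so heating would probably be needed, and at such temperatures A7 can rearrange to a silylketene. A8 is again a hindered methyl ester.
- Comparison: on structure it equals the chosen plan in regiochemical definition, and it is better in that the C4 oxygen arrives with a fluoride-labile group that would suit ring B directly. On mechanism it is less certain, because both partners are sensitive and the electronic match is only moderate, whereas carbomagnesiation of alkoxyarynes is well charted. On step economy it is comparable up to the monomer at best and then falls behind because of the ester exchange.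

Key step: step 4

Assumption: pentylmagnesium bromide 8 is used as a commercial ethereal solution, titrated before use.

Remark on the structures: re-deriving the aryne regiochemistry from the positions of iodine, sulfonate and methoxy in 7 confirms 7 and 13 as drawn, so no structure needs correcting. The weak point is the differentiation of the two hydroxyls of 2, whose acidities are too close for a dependable direct mono-benzylation. It is therefore done by a silyl relay (4, 5), telescoped so that the precursor is still reached in three steps.

Acid 13 is divided into two portions, slightly less than half for steps 5 and 6 and the remainder for step 7.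

## Route

Step 1
Reactants: 1 5-iodovanillin (4-hydroxy-3-iodo-5-methoxybenzaldehyde)
Product: 2 2-iodo-6-methoxybenzene-1,4-diol
Conditions: 30% aq. H2O2, 1 M aq. NaOH, 0 → 40 °C, N2; then aq. HCl, Na2S2O4 wash
Reagents that add atoms: hydrogen peroxide, OO
Why: Dakin oxidation: hydroperoxide adds to the aldehyde, the electron-rich aryl group (para-phenoxide) migrates to oxygen and the formate is hydrolysed in the same pot; the aryl iodide is inert to alkaline peroxide and the reducing acidic work-up protects the air-sensitive hydroquinone.

Step 2
Reactants: 2 2-iodo-6-methoxybenzene-1,4-diol; 3 4-chlorobenzenesulfonyl chloride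
Product: 5 4-[(tert-butyldimethylsilyl)oxy]-2-iodo-6-methoxyphenyl 4-chlorobenzenesulfonate, via silyl ether 4 (not isolated)
Conditions: TBSCl (1.05 equiv), Et3N (1.2 equiv), DMAP (cat.), CH2Cl2, −20 → 0 °C; then 3 (1.2 equiv), Et3N (1.5 equiv), 0 → 25 °C
Reagents that add atoms: tert-butyldimethylsilyl chloride, CC(C)(C)[Si](C)(C)Cl
Why: Sterically controlled O-silylation followed by O-sulfonylation of a phenol: the C4 hydroxyl has two ortho hydrogens whereas the C1 hydroxyl is flanked by iodine and methoxy, so one equivalent of the bulky silyl chloride should take the C4 oxygen, and the remaining flanked phenol is then sulfonylated under amine/DMAP catalysis in the same flask.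

Step 3
Reactants: 5 4-[(tert-butyldimethylsilyl)oxy]-2-iodo-6-methoxyphenyl 4-chlorobenzenesulfonate; 6 benzyl bromide
Product: 7 4-(benzyloxy)-2-iodo-6-methoxyphenyl 4-chlorobenzenesulfonate
Conditions: CsF (1.5 equiv), 6 (1.2 equiv), DMF, 25 °C
Reagents that add atoms: none
Why: One-pot desilylative Williamson etherification: fluoride cleaves the aryl silyl ether and the C4 phenoxide is alkylated at once by benzyl bromide; the aryl sulfonate and the aryl iodide are not attacked by fluoride at room temperature.

Step 4
Reactants: 7 4-(benzyloxy)-2-iodo-6-methoxyphenyl 4-chlorobenzenesulfonate; 8 pentylmagnesium bromide; 9 carbon dioxide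
Product: 13 4-(benzyloxy)-2-methoxy-6-pentylbenzoic acid, via magnesiated sulfonate 10 (not isolated), via aryne 11 (not isolated), via arylmagnesium bromide 12 (not isolated)
Conditions: i-PrMgCl (1.05 equiv), THF, −78 °C; 8 (2.5 equiv), −78 → 25 °C; CO2 (dry gas), −20 → 25 °C; aq. HCl
Reagents that add atoms: none
Why: Iodine–magnesium exchange with i-PrMgCl at −78 °C converts 7 into 10, which should persist at that temperature because the 4-chlorobenzenesulfonate is only a moderate leaving group. After 8 has been added, warming triggers β-elimination of the magnesium sulfonate and releases 11 in the presence of excess alkyl nucleophile; the positions of iodine and sulfonate allow this one aryne only. 8 adds at the aryne carbon that carried iodine, meta to methoxy, so the new aryl–magnesium bond of 12 lies ortho to methoxy, where the σ-carbanion is stabilised by the inductive pull of oxygen and by oxygen-to-magnesium coordination; the ground-state distortion of 3-alkoxyarynes points the same way. The benzyloxy group is meta to the attacked carbon and para to the metalated one, too remote to override the adjacent methoxy group. Carbon dioxide then carboxylates 12 at the metalated carbon, which places the carboxyl between methoxy and pentyl, and acid work-up gives 13. The closest known chemistry is aryne generation from 2-magnesiated aryl sulfonates and carbomagnesiation of 3-alkoxyarynes with electrophilic trapping of the arylmagnesium (three-component aryne coupling). No ring is closed and no stereocentre is formed; the selectivities needed are regiochemical, secured by the methoxy group, and exchange at iodine in preference to attack at sulfur, secured by the low temperature and the choice of sulfonate.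

Step 5
Reactants: 13 4-(benzyloxy)-2-methoxy-6-pentylbenzoic acid (first portion)
Product: 14 4-hydroxy-2-methoxy-6-pentylbenzoic acid
Conditions: H2 (1 atm), 10% Pd/C, EtOAc, 25 °C
Reagents that add atoms: none
Why: Hydrogenolysis of an aryl benzyl ether; the molecule contains no other reducible group, and the neutral, room-temperature conditions avoid decarboxylation.

Step 6
Reactants: 14 4-hydroxy-2-methoxy-6-pentylbenzoic acid; 6 benzyl bromide
Product: 15 benzyl 4-hydroxy-2-methoxy-6-pentylbenzoate
Conditions: 6 (1.05 equiv), KHCO3 (1.1 equiv), DMF, 25 °C
Reagents that add atoms: none
Why: Chemoselective carboxylate O-alkylation: KHCO3 deprotonates the carboxylic acid (pKa about 4) but not the phenol (pKa about 9–10), and SN2 attack of the carboxylate on benzyl bromide is not hampered by the two ortho substituents that would block acyl substitution.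

Step 7
Reactants: 13 4-(benzyloxy)-2-methoxy-6-pentylbenzoic acid (second portion); 15 benzyl 4-hydroxy-2-methoxy-6-pentylbenzoate
Product: 17 benzyl 4-{[4-(benzyloxy)-2-methoxy-6-pentylbenzoyl]oxy}-2-methoxy-6-pentylbenzoate, via acid chloride 16 (not isolated)
Conditions: (COCl)2, DMF (cat.), CH2Cl2, 0 → 25 °C, evaporate; then 15, Et3N, DMAP (cat.), CH2Cl2, 0 → 25 °C
Reagents that add atoms: none
Why: Acid chloride formation under Vilsmeier-type catalysis, then DMAP-catalysed O-acylation of the only free nucleophile, the phenol of 15; the ortho-methoxy and para-benzyloxy groups give the hindered acyl chloride enough acylium character to react, and the benzyl ether and benzyl ester are inert.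

Step 8
Reactants: 17 benzyl 4-{[4-(benzyloxy)-2-methoxy-6-pentylbenzoyl]oxy}-2-methoxy-6-pentylbenzoate
Product: 18 4-O-demethylplanaic acid (4-[(4-hydroxy-2-methoxy-6-pentylbenzoyl)oxy]-2-methoxy-6-pentylbenzoic acid)
Conditions: H2 (1 atm), 10% Pd/C, EtOAc, 25 °C
Reagents that add atoms: none
Why: Double hydrogenolysis of the benzyl ether and the benzyl ester under neutral conditions; the aryl ester is not hydrogenolysed and the non-nucleophilic solvent excludes transesterification.

## Compound list

1 | 5-iodovanillin (4-hydroxy-3-iodo-5-methoxybenzaldehyde) | COc1cc(C=O)cc(I)c1O | starting material
2 | 2-iodo-6-methoxybenzene-1,4-diol | COc1cc(O)cc(I)c1O | intermediate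
3 | 4-chlorobenzenesulfonyl chloride | O=S(=O)(Cl)c1ccc(Cl)cc1 | starting material
4 | 4-[(tert-butyldimethylsilyl)oxy]-2-iodo-6-methoxyphenol | COc1cc(O[Si](C)(C)C(C)(C)C)cc(I)c1O | intermediate (not isolated)
5 | 4-[(tert-butyldimethylsilyl)oxy]-2-iodo-6-methoxyphenyl 4-chlorobenzenesulfonate | COc1cc(O[Si](C)(C)C(C)(C)C)cc(I)c1OS(=O)(=O)c1ccc(Cl)cc1 | intermediate
6 | benzyl bromide | BrCc1ccccc1 | starting material
7 | 4-(benzyloxy)-2-iodo-6-methoxyphenyl 4-chlorobenzenesulfonate | COc1cc(OCc2ccccc2)cc(I)c1OS(=O)(=O)c1ccc(Cl)cc1 | intermediate
8 | pentylmagnesium bromide | CCCCC[Mg]Br | starting material
9 | carbon dioxide | O=C=O | starting material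
10 | [5-(benzyloxy)-2-{[(4-chlorophenyl)sulfonyl]oxy}-3-methoxyphenyl]magnesium chloride | COc1cc(OCc2ccccc2)cc([Mg]Cl)c1OS(=O)(=O)c1ccc(Cl)cc1 | intermediate (not isolated)
11 | 5-(benzyloxy)-3-methoxy-1,2-didehydrobenzene (5-benzyloxy-3-methoxybenzyne) | COC1=CC(OCc2ccccc2)=CC#C1 | intermediate (not isolated)
12 | [4-(benzyloxy)-2-methoxy-6-pentylphenyl]magnesium bromide | CCCCCc1cc(OCc2ccccc2)cc(OC)c1[Mg]Br | intermediate (not isolated)
13 | 4-(benzyloxy)-2-methoxy-6-pentylbenzoic acid | CCCCCc1cc(OCc2ccccc2)cc(OC)c1C(=O)O | intermediate
14 | 4-hydroxy-2-methoxy-6-pentylbenzoic acid | CCCCCc1cc(O)cc(OC)c1C(=O)O | intermediate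
15 | benzyl 4-hydroxy-2-methoxy-6-pentylbenzoate | CCCCCc1cc(O)cc(OC)c1C(=O)OCc1ccccc1 | intermediate
16 | 4-(benzyloxy)-2-methoxy-6-pentylbenzoyl chloride | CCCCCc1cc(OCc2ccccc2)cc(OC)c1C(=O)Cl | intermediate (not isolated)
17 | benzyl 4-{[4-(benzyloxy)-2-methoxy-6-pentylbenzoyl]oxy}-2-methoxy-6-pentylbenzoate | CCCCCc1cc(OC(=O)c2c(CCCCC)cc(OCc3ccccc3)cc2OC)cc(OC)c1C(=O)OCc1ccccc1 | intermediate
18 | 4-O-demethylplanaic acid (4-[(4-hydroxy-2-methoxy-6-pentylbenzoyl)oxy]-2-methoxy-6-pentylbenzoic acid) | CCCCCc1cc(OC(=O)c2c(CCCCC)cc(O)cc2OC)cc(OC)c1C(=O)O | target

## Step count and least certain steps

Total step count: 8. Longest linear sequence: 8 steps (1 → 2 → 5 → 7 → 13 → 14 → 15 → 17 → 18); 13 enters step 7 a second time as the acyl half.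

Step 4 (key step). The most likely failure is diversion of the aryne away from carbomagnesiation: attack of a Grignard reagent at the sulfur of the sulfonate, capture of 11 by the arylmagnesium species 10 or 12 instead of 8, or hydride transfer from the β-position of the alkyl Grignard reagent to the aryne. Some erosion of regioselectivity by the remote benzyloxy group is also possible, and carboxylation of surplus 8 would consume CO2 and complicate the acid–base isolation. The fallback avoids the aryne altogether and uses the fact that 7 already has iodine where the pentyl group belongs and oxygen where the carboxyl belongs. It sets out from 7: Negishi coupling with pentylzinc bromide (PdCl2(dppf), THF, 50 °C) at the carbon–iodine bond should give 4-(benzyloxy)-2-methoxy-6-pentylphenyl 4-chlorobenzenesulfonate F1. Cleavage of the sulfonate (KOH, MeOH/THF, reflux) should give 4-(benzyloxy)-2-methoxy-6-pentylphenol F2. Triflation (Tf2O, pyridine, CH2Cl2, 0 °C) should give 4-(benzyloxy)-2-methoxy-6-pentylphenyl trifluoromethanesulfonate F3. Palladium-catalysed hydroxycarbonylation of the triflate (Pd(OAc)2, dppf, KOAc, CO 1 atm, DMSO, 70 °C) comes back to the route at 13. This is three steps longer, but each step is standard and the regiochemistry is fixed by the substrate.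

Step 2. The most likely failure is incomplete steric discrimination in the silylation (some silylation of the flanked hydroxyl, or bis-silylation), which the one-pot sulfonylation would carry forward as isomeric sulfonates; sluggish sulfonylation of the flanked phenol is a second possibility. The fallback replaces steric control by control through basicity. It sets out from 2: full deprotonation to the dianion (KOt-Bu 2.1 equiv, THF/DMF, 0 °C, argon) and addition of one equivalent of 6 should alkylate the more basic and less hindered C4 phenoxide first and give 4-(benzyloxy)-2-iodo-6-methoxyphenol F4. Sulfonylation with 3 (Et3N, DMAP, CH2Cl2) comes back to the route at 7, bypassing 4 and 5.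

Step 7. The most likely failure is slow acyl transfer at the di-ortho-substituted carbonyl, so that hydrolysis of 16 by adventitious water or acyl exchange wins. The fallback changes the acyl donor and the mechanism from base-mediated nucleophilic catalysis to an acid-mediated acylium pathway. It sets out from 13 and 15: trifluoroacetic anhydride in toluene at 25 °C converts 13 into 4-(benzyloxy)-2-methoxy-6-pentylbenzoic trifluoroacetic anhydride F5, which ionises readily because the ortho-methoxy and para-benzyloxy groups stabilise the acylium ion, and the phenol of 15 is acylated without base; it comes back to the route at 17.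

Step 6. The most likely failure is loss of chemoselectivity, with benzylation at the phenol oxygen as well as at the carboxylate, or decarboxylation of the electron-rich acid 14 during handling. The fallback dispenses with carboxyl protection. It sets out from 14: double deprotonation (NaH 2.1 equiv, THF, 0 °C) and acylation of the far more nucleophilic phenoxide with acid chloride 16 should give 4-{[4-(benzyloxy)-2-methoxy-6-pentylbenzoyl]oxy}-2-methoxy-6-pentylbenzoic acid F6. Hydrogenolysis (H2, Pd/C, EtOAc) comes back to the route at 18, bypassing 15 and 17.

## Further compounds

F1 | step 4 | 4-(benzyloxy)-2-methoxy-6-pentylphenyl 4-chlorobenzenesulfonate | CCCCCc1cc(OCc2ccccc2)cc(OC)c1OS(=O)(=O)c1ccc(Cl)cc1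
F2 | step 4 | 4-(benzyloxy)-2-methoxy-6-pentylphenol | CCCCCc1cc(OCc2ccccc2)cc(OC)c1O
F3 | step 4 | 4-(benzyloxy)-2-methoxy-6-pentylphenyl trifluoromethanesulfonate | CCCCCc1cc(OCc2ccccc2)cc(OC)c1OS(=O)(=O)C(F)(F)F
F4 | step 2 | 4-(benzyloxy)-2-iodo-6-methoxyphenol | COc1cc(OCc2ccccc2)cc(I)c1O
F5 | step 7 | 4-(benzyloxy)-2-methoxy-6-pentylbenzoic trifluoroacetic anhydride | CCCCCc1cc(OCc2ccccc2)cc(OC)c1C(=O)OC(=O)C(F)(F)F
F6 | step 6 | 4-{[4-(benzyloxy)-2-methoxy-6-pentylbenzoyl]oxy}-2-methoxy-6-pentylbenzoic acid | CCCCCc1cc(OC(=O)c2c(CCCCC)cc(OCc3ccccc3)cc2OC)cc(OC)c1C(=O)O
A1 | alternative 1 | dimethyl 2-(1-methoxyethylidene)-3-pentylpentanedioate (racemic, alkene geometry not fixed) | COC(C)=C(C(=O)OC)C(CCCCC)CC(=O)OC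
A2 | alternative 1 | methyl 2-methoxy-4-oxo-6-pentylcyclohex-2-ene-1-carboxylate (racemic) | CCCCCC1CC(=O)C=C(OC)C1C(=O)OC
A3 | alternative 1 | methyl 4-hydroxy-2-methoxy-6-pentylbenzoate | CCCCCc1cc(O)cc(OC)c1C(=O)OC
A4 | alternative 2 | benzyl 2-methoxy-6-pentyl-4-[(3,5,7-trioxododecanoyl)oxy]benzoate | CCCCCC(=O)CC(=O)CC(=O)CC(=O)Oc1cc(CCCCC)c(C(=O)OCc2ccccc2)c(OC)c1
A5 | alternative 2 | benzyl 4-[(2,4-dihydroxy-6-pentylbenzoyl)oxy]-2-methoxy-6-pentylbenzoate | CCCCCc1cc(OC(=O)c2c(CCCCC)cc(O)cc2O)cc(OC)c1C(=O)OCc1ccccc1
A6 | alternative 3 | methyl 6-methoxy-2-oxo-4-pentyl-2H-pyran-5-carboxylate | CCCCCC1=CC(=O)OC(OC)=C1C(=O)OC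
A7 | alternative 3 | ethynyloxytri(propan-2-yl)silane (triisopropylsilyloxyethyne) | C#CO[Si](C(C)C)(C(C)C)C(C)C
A8 | alternative 3 | methyl 2-methoxy-6-pentyl-4-[(triisopropylsilyl)oxy]benzoate | CCCCCc1cc(O[Si](C(C)C)(C(C)C)C(C)C)cc(OC)c1C(=O)OC
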